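A direct plan would keep a bought phloroglucinol as ring A, convert it into ortho-silylaryl triflate A1, and close ring C by adding arylpropiolic acid A2 to the derived aryne.
The C8 side arm would then be oxidised to 8-formylflavone A3, the chain attached by catalytic asymmetric allylboration to carbinol A4, and the carbinol oxygen removed through a xanthate.
Its weakest points would be:
- the long protecting-group and directing-group run-up to A1, which adds no skeletal bond, followed by an aryne cascade in which the site of oxygen attack, acyl shift against protonation, and 6-endo against 5-exo closure all rest on substituent bias;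
- the allylboration, which would set the only stereocentre late, by catalyst control on a hindered, chelating, doubly ortho-substituted aldehyde, and would create a second stereocentre only to destroy it;
- the tin hydride deoxygenation of the benzylic xanthate beside an isopropenyl group and a chromone enone, the step one would least like to run on precious late material.

**Plan of the new route**

Retrosynthesis: ring C is opened first (O1–C2, then C3–C4 to an aldehyde and an arylalkyne, then C4–C4a), and ring A itself is then cut at C8–C8a, C7–C6 and C4a–C8a; the C8–C1'' bond is never cut.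
Enabling feature: ring A is a phloroglucinol whose carbon substituent sits on C8 between the oxygen-bearing C7 and C8a, the O–C(alkyl)–O pattern that a siloxyalkyne (C7, C8) and a vinylketene (C8a as ketene carbonyl, then C4a, C5, C6) give in a cyclobutenone benzannulation.
The chain C8–C1''–C2''(isopropenyl)–C3''–C4''–C5''–CH3 is the opened cyclohexene ring of (R)-limonene, so C2'' is bought and the former limonene C2 becomes the alkyne carbon that ends as C8.
Order of rings: B (bought), A (benzannulation around the chain terminus), C (last).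
The annulation delivers the three ring-A oxygens differentiated (free OH at C8a, silyl ether at C7, allyl ether at C5), so formylation and pyranone closure each have one possible site.
Hence no aryne, no asymmetric catalysis, no deoxygenation and no chain attachment to a finished flavone occur.

Key step: step 7

Assumption: commercial (+)-limonene oxide is the cis/trans epoxide mixture of the (4R) series; both epoxide isomers should converge on the same keto aldehyde in step 1.

**Chain fragment (siloxyalkyne)**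

Step 1
Reactants: 1 (4R)-limonene 1,2-oxide [(4R)-1-methyl-4-(prop-1-en-2-yl)-7-oxabicyclo[4.1.0]heptane, cis/trans mixture]
Product: 2 (3R)-6-oxo-3-(prop-1-en-2-yl)heptanal
Conditions: H5IO6 (1.1 equiv), THF–H2O, 0 °C → rt
Reagents that add atoms: water, O
Why: Acid-promoted epoxide hydrolysis and periodate glycol cleavage (Malaprade reaction) in one flask; the terpene stereocentre that becomes C2'' is not involved and both epoxide isomers give the same product.

Step 2
Reactants: 2 (3R)-6-oxo-3-(prop-1-en-2-yl)heptanal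
Product: 3 (5R)-8,8-dibromo-5-(prop-1-en-2-yl)oct-7-en-2-one
Conditions: CBr4 (2 equiv), PPh3 (4 equiv), CH2Cl2, 0 °C
Reagents that add atoms: carbon tetrabromide, BrC(Br)(Br)Br
Why: Corey–Fuchs dibromoolefination is a non-basic Wittig-type reaction that takes the aldehyde and leaves the methyl ketone, so the intramolecular aldol reaction of the keto aldehyde is avoided.

Step 3
Reactants: 3 (5R)-8,8-dibromo-5-(prop-1-en-2-yl)oct-7-en-2-one
Product: 4 (5R)-8,8-dibromo-2-methyl-5-(prop-1-en-2-yl)oct-7-en-2-ol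
Conditions: MeMgBr (1.3 equiv), THF, −78 → 0 °C; sat. NH4Cl
Reagents that add atoms: methylmagnesium bromide, C[Mg]Br
Why: Grignard addition to the methyl ketone builds the tertiary carbinol C5''; a methyl Grignard reagent should not undergo halogen–magnesium exchange with the 1,1-dibromoalkene at this temperature.

Step 4
Reactants: 4 (5R)-8,8-dibromo-2-methyl-5-(prop-1-en-2-yl)oct-7-en-2-ol
Product: 5 {[(5R)-8,8-dibromo-2-methyl-5-(prop-1-en-2-yl)oct-7-en-2-yl]oxy}triethylsilane
Conditions: Et3SiOTf, 2,6-lutidine, CH2Cl2, −78 → 0 °C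
Reagents that add atoms: triethylsilyl trifluoromethanesulfonate, CC[Si](CC)(CC)OS(=O)(=O)C(F)(F)F
Why: Silyl triflate silylation of the tertiary alcohol, so that no hydroxyl can trap the ketenes of step 7; the ether is fluoride-labile for the final step.

Step 5
Reactants: 5 {[(5R)-8,8-dibromo-2-methyl-5-(prop-1-en-2-yl)oct-7-en-2-yl]oxy}triethylsilane
Product: 8 triethyl({(5R)-2-methyl-5-(prop-1-en-2-yl)-8-[(triisopropylsilyl)oxy]oct-7-yn-2-yl}oxy)silane, via lithium acetylide 6 (not isolated), via lithium ynolate 7 (not isolated)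
Conditions: n-BuLi (2.2 equiv), THF, −78 → 0 °C; then t-BuOOLi (from t-BuOOH and LiN(SiMe3)2), −78 → 0 °C; then i-Pr3SiOTf, −78 °C → rt
Reagents that add atoms: tert-butyl hydroperoxide (as its lithium salt, delivers the oxygen), CC(C)(C)OO; triisopropylsilyl trifluoromethanesulfonate, CC(C)[Si](OS(=O)(=O)C(F)(F)F)(C(C)C)C(C)C
Why: The second stage of the Corey–Fuchs reaction gives the lithium acetylide, electrophilic oxygenation of the acetylide by lithium tert-butyl peroxide gives the ynolate, and the bulky silyl triflate silylates it on oxygen to the isolable siloxyalkyne.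

**Cyclobutenone partner**

Step 6
Reactants: 9 3-ethoxycyclobut-2-en-1-one
Product: 10 3-(allyloxy)cyclobut-2-en-1-one
Conditions: allyl alcohol (10 equiv), camphorsulfonic acid (5 mol%), benzene, 40 °C, ethanol removed under reduced pressure
Reagents that add atoms: allyl alcohol, C=CCO
Why: Acid-catalysed exchange of the alkoxy group of a vinylogous ester (addition–elimination at C3) driven by excess alcohol; allyl is chosen because it is later removed without acid.

**Key step and ring A functionalisation**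

Step 7
Reactants: 8 triethyl({(5R)-2-methyl-5-(prop-1-en-2-yl)-8-[(triisopropylsilyl)oxy]oct-7-yn-2-yl}oxy)silane; 10 3-(allyloxy)cyclobut-2-en-1-one (1.2 equiv)
Product: 15 5-(allyloxy)-2-{(2R)-5-methyl-2-(prop-1-en-2-yl)-5-[(triethylsilyl)oxy]hexyl}-3-[(triisopropylsilyl)oxy]phenol, via vinylketene 11 (not isolated), via vinylcyclobutenone 12 (not isolated), via dienylketene 13 (not isolated), via cyclohexadienone 14 (not isolated)
Conditions: toluene, 80 °C, then 110 °C, sealed tube, argon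
Reagents that add atoms: none
Why: Thermal 4π-electrocyclic opening of 10 gives vinylketene 11, which adds [2+2] to the electron-rich siloxyalkyne 8 (its chain-bearing carbon, the future C8, bonds to the ketene carbonyl carbon, the future C8a) to give 12; a second 4π opening gives dienylketene 13, 6π-electrocyclisation gives 14 and tautomerisation gives phenol 15. The closest known reaction type is the Danheiser benzannulation of cyclobutenones with trialkylsiloxyalkynes to resorcinol monosilyl ethers; a 3-alkoxycyclobutenone is the less tested partner. Ring A is closed by 6π-electrocyclic closure of the dienylketene (C8a–C4a) after the [2+2] step has formed C8–C8a and C7–C6. No stereocentre is created and C2'', two bonds from the alkyne, is untouched. The step needs one orientation of ketene addition, which the polarisation of the ynol ether (nucleophilic at the carbon β to oxygen) secures, and it must spare the isopropenyl and allyl alkenes, which are far less nucleophilic than the siloxyalkyne. The ring oxygens emerge differentiated: free OH at C8a from the ketene carbonyl, silyl ether at C7 from 8, allyl ether at C5 from 10.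

Step 8
Reactants: 15 5-(allyloxy)-2-{(2R)-5-methyl-2-(prop-1-en-2-yl)-5-[(triethylsilyl)oxy]hexyl}-3-[(triisopropylsilyl)oxy]phenol
Product: 16 6-(allyloxy)-2-hydroxy-3-{(2R)-5-methyl-2-(prop-1-en-2-yl)-5-[(triethylsilyl)oxy]hexyl}-4-[(triisopropylsilyl)oxy]benzaldehyde
Conditions: MgCl2 (2 equiv), Et3N (4 equiv), (CH2O)n (6 equiv), MeCN, 80 °C; sat. NH4Cl
Reagents that add atoms: formaldehyde (as paraformaldehyde), C=O
Why: Magnesium-mediated ortho-formylation (Casnati–Skattebøl): the magnesium phenoxide delivers formaldehyde to the only free ortho position, C4a, and the benzylic alkoxide is oxidised in situ by hydride transfer to a second formaldehyde, while the para position C6 lies outside the chelate.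

**Ring B fragment (arylalkyne)**

Step 9
Reactants: 17 2,4-dihydroxybenzaldehyde
Product: 18 2,4-bis[(triisopropylsilyl)oxy]benzaldehyde
Conditions: i-Pr3SiCl (2.5 equiv), imidazole, DMAP (cat.), DMF, rt → 40 °C
Reagents that add atoms: chlorotriisopropylsilane, CC(C)[Si](Cl)(C(C)C)C(C)C
Why: Silylation of both phenols; the triisopropylsilyl ethers should resist the organolithium and amine conditions ahead and fall to fluoride at the end.

Step 10
Reactants: 18 2,4-bis[(triisopropylsilyl)oxy]benzaldehyde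
Product: 19 1-ethynyl-2,4-bis[(triisopropylsilyl)oxy]benzene
Conditions: Me3SiCHN2, n-BuLi, THF, −78 °C → rt; sat. NH4Cl
Reagents that add atoms: (trimethylsilyl)diazomethane, C[Si](C)(C)C=[N+]=[N-]
Why: Colvin rearrangement (addition, Peterson elimination, loss of N2 and 1,2-shift in the alkylidene carbene) gives the terminal alkyne without the carbonate–methanol medium that would cleave aryl silyl ethers.

**Ring C and end game**

Step 11
Reactants: 16 6-(allyloxy)-2-hydroxy-3-{(2R)-5-methyl-2-(prop-1-en-2-yl)-5-[(triethylsilyl)oxy]hexyl}-4-[(triisopropylsilyl)oxy]benzaldehyde; 19 1-ethynyl-2,4-bis[(triisopropylsilyl)oxy]benzene (2.5 equiv)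
Product: 21 3-(allyloxy)-2-(3-{2,4-bis[(triisopropylsilyl)oxy]phenyl}-1-hydroxyprop-2-yn-1-yl)-6-{(2R)-5-methyl-2-(prop-1-en-2-yl)-5-[(triethylsilyl)oxy]hexyl}-5-[(triisopropylsilyl)oxy]phenol (both carbinol epimers), via lithium acetylide 20 (not isolated)
Conditions: 19, n-BuLi (2.4 equiv), THF, −78 °C; then 16, −78 → 0 °C; sat. NH4Cl
Reagents that add atoms: none
Why: 1,2-Addition of the lithium acetylide to the aldehyde, the first equivalent being consumed by the phenol; the carbinol centre forms unselectively, which is of no consequence because it is oxidised in step 12.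

Step 12
Reactants: 21 3-(allyloxy)-2-(3-{2,4-bis[(triisopropylsilyl)oxy]phenyl}-1-hydroxyprop-2-yn-1-yl)-6-{(2R)-5-methyl-2-(prop-1-en-2-yl)-5-[(triethylsilyl)oxy]hexyl}-5-[(triisopropylsilyl)oxy]phenol
Product: 24 5-(allyloxy)-2-{2,4-bis[(triisopropylsilyl)oxy]phenyl}-8-{(2R)-5-methyl-2-(prop-1-en-2-yl)-5-[(triethylsilyl)oxy]hexyl}-7-[(triisopropylsilyl)oxy]-4H-chromen-4-one, via ynone 22 (not isolated), via enaminone 23 (not isolated)
Conditions: activated MnO2 (15 equiv), CH2Cl2, rt; filtration; then Et2NH (5 equiv), EtOH, rt → 60 °C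
Reagents that add atoms: none
Why: MnO2 oxidises the benzylic propargylic alcohol to the ynone, diethylamine adds to give the enaminone, and the C8a hydroxyl, the only free phenol, displaces the amine by addition–elimination, so ring C closes in the 6-endo sense to the flavone and the 5-exo aurone pathway is excluded.

Step 13
Reactants: 24 5-(allyloxy)-2-{2,4-bis[(triisopropylsilyl)oxy]phenyl}-8-{(2R)-5-methyl-2-(prop-1-en-2-yl)-5-[(triethylsilyl)oxy]hexyl}-7-[(triisopropylsilyl)oxy]-4H-chromen-4-one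
Product: 26 2-(2,4-dihydroxyphenyl)-5,7-dihydroxy-8-[(2R)-5-hydroxy-5-methyl-2-(prop-1-en-2-yl)hexyl]-4H-chromen-4-one, via 5-hydroxyflavone 25 (not isolated)
Conditions: Pd(PPh3)4 (5 mol%), morpholine (10 equiv), THF, rt; then Bu4NF (6 equiv), AcOH (6 equiv), THF, 0 °C → rt
Reagents that add atoms: none
Why: Tsuji–Trost-type deallylation by zerovalent palladium, the allyl cation being taken up by morpholine, frees the chelated C5 hydroxyl, and buffered fluoride then cleaves the three aryl silyl ethers and the tertiary silyl ether; no acid is used, so the isopropenyl group and the tertiary carbinol should survive.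

**Compound list**

1 | (4R)-limonene 1,2-oxide [(4R)-1-methyl-4-(prop-1-en-2-yl)-7-oxabicyclo[4.1.0]heptane, cis/trans mixture] | C=C(C)[C@@H]1CCC2(C)OC2C1 | starting material
2 | (3R)-6-oxo-3-(prop-1-en-2-yl)heptanal | C=C(C)[C@H](CCC(C)=O)CC=O | intermediate
3 | (5R)-8,8-dibromo-5-(prop-1-en-2-yl)oct-7-en-2-one | C=C(C)[C@H](CCC(C)=O)CC=C(Br)Br | intermediate
4 | (5R)-8,8-dibromo-2-methyl-5-(prop-1-en-2-yl)oct-7-en-2-ol | C=C(C)[C@H](CCC(C)(C)O)CC=C(Br)Br | intermediate
5 | {[(5R)-8,8-dibromo-2-methyl-5-(prop-1-en-2-yl)oct-7-en-2-yl]oxy}triethylsilane | C=C(C)[C@H](CCC(C)(C)O[Si](CC)(CC)CC)CC=C(Br)Br | intermediate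
6 | {(4R)-7-methyl-4-(prop-1-en-2-yl)-7-[(triethylsilyl)oxy]oct-1-yn-1-yl}lithium | C=C(C)[C@H](CCC(C)(C)O[Si](CC)(CC)CC)CC#C[Li] | intermediate
7 | lithium (4R)-7-methyl-4-(prop-1-en-2-yl)-7-[(triethylsilyl)oxy]oct-1-yn-1-olate | C=C(C)[C@H](CCC(C)(C)O[Si](CC)(CC)CC)CC#CO[Li] | intermediate
8 | triethyl({(5R)-2-methyl-5-(prop-1-en-2-yl)-8-[(triisopropylsilyl)oxy]oct-7-yn-2-yl}oxy)silane | C=C(C)[C@H](CCC(C)(C)O[Si](CC)(CC)CC)CC#CO[Si](C(C)C)(C(C)C)C(C)C | intermediate
9 | 3-ethoxycyclobut-2-en-1-one | CCOC1=CC(=O)C1 | starting material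
10 | 3-(allyloxy)cyclobut-2-en-1-one | C=CCOC1=CC(=O)C1 | intermediate
11 | 3-(allyloxy)buta-1,3-dien-1-one | C=CCOC(=C)C=C=O | intermediate
12 | 4-[1-(allyloxy)ethenyl]-2-{(2R)-5-methyl-2-(prop-1-en-2-yl)-5-[(triethylsilyl)oxy]hexyl}-3-[(triisopropylsilyl)oxy]cyclobut-2-en-1-one (both C4 epimers) | C=C(C)[C@H](CCC(C)(C)O[Si](CC)(CC)CC)CC1=C(O[Si](C(C)C)(C(C)C)C(C)C)C(C(=C)OCC=C)C1=O | intermediate
13 | (3E)-5-(allyloxy)-2-{(2R)-5-methyl-2-(prop-1-en-2-yl)-5-[(triethylsilyl)oxy]hexyl}-3-[(triisopropylsilyl)oxy]hexa-1,3,5-trien-1-one | C=C(C)[C@H](CCC(C)(C)O[Si](CC)(CC)CC)CC(=C=O)/C(O[Si](C(C)C)(C(C)C)C(C)C)=C\C(=C)OCC=C | intermediate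
14 | 5-(allyloxy)-2-{(2R)-5-methyl-2-(prop-1-en-2-yl)-5-[(triethylsilyl)oxy]hexyl}-3-[(triisopropylsilyl)oxy]cyclohexa-2,4-dien-1-one | C=C(C)[C@H](CCC(C)(C)O[Si](CC)(CC)CC)CC1=C(O[Si](C(C)C)(C(C)C)C(C)C)C=C(OCC=C)CC1=O | intermediate
15 | 5-(allyloxy)-2-{(2R)-5-methyl-2-(prop-1-en-2-yl)-5-[(triethylsilyl)oxy]hexyl}-3-[(triisopropylsilyl)oxy]phenol | C=C(C)[C@H](CCC(C)(C)O[Si](CC)(CC)CC)Cc1c(O)cc(OCC=C)cc1O[Si](C(C)C)(C(C)C)C(C)C | intermediate
16 | 6-(allyloxy)-2-hydroxy-3-{(2R)-5-methyl-2-(prop-1-en-2-yl)-5-[(triethylsilyl)oxy]hexyl}-4-[(triisopropylsilyl)oxy]benzaldehyde | C=C(C)[C@H](CCC(C)(C)O[Si](CC)(CC)CC)Cc1c(O)c(C=O)c(OCC=C)cc1O[Si](C(C)C)(C(C)C)C(C)C | intermediate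
17 | 2,4-dihydroxybenzaldehyde | O=Cc1ccc(O)cc1O | starting material
18 | 2,4-bis[(triisopropylsilyl)oxy]benzaldehyde | O=Cc1ccc(O[Si](C(C)C)(C(C)C)C(C)C)cc1O[Si](C(C)C)(C(C)C)C(C)C | intermediate
19 | 1-ethynyl-2,4-bis[(triisopropylsilyl)oxy]benzene | C#Cc1ccc(O[Si](C(C)C)(C(C)C)C(C)C)cc1O[Si](C(C)C)(C(C)C)C(C)C | intermediate
20 | ({2,4-bis[(triisopropylsilyl)oxy]phenyl}ethynyl)lithium | [Li]C#Cc1ccc(O[Si](C(C)C)(C(C)C)C(C)C)cc1O[Si](C(C)C)(C(C)C)C(C)C | intermediate
21 | 3-(allyloxy)-2-(3-{2,4-bis[(triisopropylsilyl)oxy]phenyl}-1-hydroxyprop-2-yn-1-yl)-6-{(2R)-5-methyl-2-(prop-1-en-2-yl)-5-[(triethylsilyl)oxy]hexyl}-5-[(triisopropylsilyl)oxy]phenol (both carbinol epimers) | C=C(C)[C@H](CCC(C)(C)O[Si](CC)(CC)CC)Cc1c(O)c(C(O)C#Cc2ccc(O[Si](C(C)C)(C(C)C)C(C)C)cc2O[Si](C(C)C)(C(C)C)C(C)C)c(OCC=C)cc1O[Si](C(C)C)(C(C)C)C(C)C | intermediate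
22 | 1-[6-(allyloxy)-2-hydroxy-3-{(2R)-5-methyl-2-(prop-1-en-2-yl)-5-[(triethylsilyl)oxy]hexyl}-4-[(triisopropylsilyl)oxy]phenyl]-3-{2,4-bis[(triisopropylsilyl)oxy]phenyl}prop-2-yn-1-one | C=C(C)[C@H](CCC(C)(C)O[Si](CC)(CC)CC)Cc1c(O)c(C(=O)C#Cc2ccc(O[Si](C(C)C)(C(C)C)C(C)C)cc2O[Si](C(C)C)(C(C)C)C(C)C)c(OCC=C)cc1O[Si](C(C)C)(C(C)C)C(C)C | intermediate
23 | 1-[6-(allyloxy)-2-hydroxy-3-{(2R)-5-methyl-2-(prop-1-en-2-yl)-5-[(triethylsilyl)oxy]hexyl}-4-[(triisopropylsilyl)oxy]phenyl]-3-{2,4-bis[(triisopropylsilyl)oxy]phenyl}-3-(diethylamino)prop-2-en-1-one | C=C(C)[C@H](CCC(C)(C)O[Si](CC)(CC)CC)Cc1c(O)c(C(=O)C=C(N(CC)CC)c2ccc(O[Si](C(C)C)(C(C)C)C(C)C)cc2O[Si](C(C)C)(C(C)C)C(C)C)c(OCC=C)cc1O[Si](C(C)C)(C(C)C)C(C)C | intermediate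
24 | 5-(allyloxy)-2-{2,4-bis[(triisopropylsilyl)oxy]phenyl}-8-{(2R)-5-methyl-2-(prop-1-en-2-yl)-5-[(triethylsilyl)oxy]hexyl}-7-[(triisopropylsilyl)oxy]-4H-chromen-4-one | C=C(C)[C@H](CCC(C)(C)O[Si](CC)(CC)CC)Cc1c(O[Si](C(C)C)(C(C)C)C(C)C)cc(OCC=C)c2c(=O)cc(-c3ccc(O[Si](C(C)C)(C(C)C)C(C)C)cc3O[Si](C(C)C)(C(C)C)C(C)C)oc12 | intermediate
25 | 2-{2,4-bis[(triisopropylsilyl)oxy]phenyl}-5-hydroxy-8-{(2R)-5-methyl-2-(prop-1-en-2-yl)-5-[(triethylsilyl)oxy]hexyl}-7-[(triisopropylsilyl)oxy]-4H-chromen-4-one | C=C(C)[C@H](CCC(C)(C)O[Si](CC)(CC)CC)Cc1c(O[Si](C(C)C)(C(C)C)C(C)C)cc(O)c2c(=O)cc(-c3ccc(O[Si](C(C)C)(C(C)C)C(C)C)cc3O[Si](C(C)C)(C(C)C)C(C)C)oc12 | intermediate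
26 | 2-(2,4-dihydroxyphenyl)-5,7-dihydroxy-8-[(2R)-5-hydroxy-5-methyl-2-(prop-1-en-2-yl)hexyl]-4H-chromen-4-one | C=C(C)[C@H](CCC(C)(C)O)Cc1c(O)cc(O)c2c(=O)cc(-c3ccc(O)cc3O)oc12 | target

**Count and risks**

Total: 13 steps. Longest linear sequence: 10 steps (steps 1–5, 7, 8, 11–13).

Step 7 (benzannulation). The vinylogous-ester stabilisation of 10 may slow its electrocyclic opening, so that 8 isomerises by 1,3-silyl shift to a silylketene before it is trapped, or the product phenol may be acylated by surplus vinylketene. The fallback sets out from 8, returns to the route at 15, and introduces the C5 oxygen only after the annulation. Cyclobut-2-en-1-one F1, set free from commercial 3-bromocyclobutanone with Bu3N, opens readily and would be heated with 8 to give 2-{(2R)-5-methyl-2-(prop-1-en-2-yl)-5-[(triethylsilyl)oxy]hexyl}-3-[(triisopropylsilyl)oxy]phenol F2. Iridium-catalysed C–H borylation ([Ir(OMe)(cod)]2, 4,4'-di-tert-butyl-2,2'-bipyridine, B2pin2, THF, 60 °C) should go to the only ring C–H without an ortho substituent and give the aryl boronate F3. Oxidation with NaBO3 in THF–water would give 4-{(2R)-5-methyl-2-(prop-1-en-2-yl)-5-[(triethylsilyl)oxy]hexyl}-5-[(triisopropylsilyl)oxy]benzene-1,3-diol F4. Allyl bromide (1 equiv) and K2CO3 in acetone should etherify the unhindered hydroxyl in preference to the one flanked by the branched chain, which gives 15.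

Step 5 (acetylide to siloxyalkyne). Oxygen transfer from the peroxide to the acetylide may be incomplete, or the ynolate may be protonated or silylated on carbon. The fallback sets out from 2, returns at 7 and then 8, and makes the ynolate by Kowalski ester homologation. Pinnick oxidation (NaClO2, NaH2PO4, 2-methylbut-2-ene) would give (3R)-6-oxo-3-(prop-1-en-2-yl)heptanoic acid F5. MeMgBr (3 equiv), to which the carboxylate is inert, would give (3R)-6-hydroxy-6-methyl-3-(prop-1-en-2-yl)heptanoic acid F6. Me3SiCHN2 in methanol–toluene would give the methyl ester F7, and Et3SiOTf with 2,6-lutidine would give methyl (3R)-6-methyl-3-(prop-1-en-2-yl)-6-[(triethylsilyl)oxy]heptanoate F8. Treatment of F8 with LiCHBr2 (from CH2Br2 and lithium 2,2,6,6-tetramethylpiperidide) and then n-BuLi would pass through the lithium enolate of the dibromomethyl ketone F9, which rearranges on warming to ynolate 7; i-Pr3SiOTf would then give 8.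

Step 6 (alkoxy exchange on the cyclobutenone). The alcohol may open the strained ring by attack at the carbonyl and retro-Claisen cleavage instead of exchanging at C3. The fallback sets out from 9 and returns at 10. Hydrolysis with dilute aqueous HCl would give cyclobutane-1,3-dione F10, and Mitsunobu O-alkylation of its acidic enol with allyl alcohol (PPh3, diisopropyl azodicarboxylate, THF, 0 °C) would give 10 without an acid–alcohol medium.

**Further compounds**

F1 | step 7 | cyclobut-2-en-1-one | O=C1C=CC1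
F2 | step 7 | 2-{(2R)-5-methyl-2-(prop-1-en-2-yl)-5-[(triethylsilyl)oxy]hexyl}-3-[(triisopropylsilyl)oxy]phenol | C=C(C)[C@H](CCC(C)(C)O[Si](CC)(CC)CC)Cc1c(O)cccc1O[Si](C(C)C)(C(C)C)C(C)C
F3 | step 7 | 2-{(2R)-5-methyl-2-(prop-1-en-2-yl)-5-[(triethylsilyl)oxy]hexyl}-5-(4,4,5,5-tetramethyl-1,3,2-dioxaborolan-2-yl)-3-[(triisopropylsilyl)oxy]phenol | C=C(C)[C@H](CCC(C)(C)O[Si](CC)(CC)CC)Cc1c(O)cc(B2OC(C)(C)C(C)(C)O2)cc1O[Si](C(C)C)(C(C)C)C(C)C
F4 | step 7 | 4-{(2R)-5-methyl-2-(prop-1-en-2-yl)-5-[(triethylsilyl)oxy]hexyl}-5-[(triisopropylsilyl)oxy]benzene-1,3-diol | C=C(C)[C@H](CCC(C)(C)O[Si](CC)(CC)CC)Cc1c(O)cc(O)cc1O[Si](C(C)C)(C(C)C)C(C)C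
F5 | step 5 | (3R)-6-oxo-3-(prop-1-en-2-yl)heptanoic acid | C=C(C)[C@H](CCC(C)=O)CC(=O)O
F6 | step 5 | (3R)-6-hydroxy-6-methyl-3-(prop-1-en-2-yl)heptanoic acid | C=C(C)[C@H](CCC(C)(C)O)CC(=O)O
F7 | step 5 | methyl (3R)-6-hydroxy-6-methyl-3-(prop-1-en-2-yl)heptanoate | C=C(C)[C@H](CCC(C)(C)O)CC(=O)OC
F8 | step 5 | methyl (3R)-6-methyl-3-(prop-1-en-2-yl)-6-[(triethylsilyl)oxy]heptanoate | C=C(C)[C@H](CCC(C)(C)O[Si](CC)(CC)CC)CC(=O)OC
F9 | step 5 | lithium (4R)-1,1-dibromo-7-methyl-4-(prop-1-en-2-yl)-7-[(triethylsilyl)oxy]oct-1-en-2-olate | C=C(C)[C@H](CCC(C)(C)O[Si](CC)(CC)CC)CC(O[Li])=C(Br)Br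
F10 | step 6 | cyclobutane-1,3-dione | O=C1CC(=O)C1
A1 | direct plan | 3,5-bis(methoxymethoxy)-2-{[(triisopropylsilyl)oxy]methyl}-6-(trimethylsilyl)phenyl trifluoromethanesulfonate | COCOc1cc(OCOC)c([Si](C)(C)C)c(OS(=O)(=O)C(F)(F)F)c1CO[Si](C(C)C)(C(C)C)C(C)C
A2 | direct plan | 3-[2,4-bis(methoxymethoxy)phenyl]prop-2-ynoic acid | OC(=O)C#Cc1ccc(OCOC)cc1OCOC
A3 | direct plan | 2-[2,4-bis(methoxymethoxy)phenyl]-5,7-bis(methoxymethoxy)-4-oxo-4H-chromene-8-carbaldehyde | COCOc1cc(OCOC)c2c(=O)cc(-c3ccc(OCOC)cc3OCOC)oc2c1C=O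
A4 | direct plan | 2-[2,4-bis(methoxymethoxy)phenyl]-8-{(1S,2S)-1-hydroxy-5-methyl-2-(prop-1-en-2-yl)-5-[(triethylsilyl)oxy]hexyl}-5,7-bis(methoxymethoxy)-4H-chromen-4-one | C=C(C)[C@H](CCC(C)(C)O[Si](CC)(CC)CC)[C@H](O)c1c(OCOC)cc(OCOC)c2c(=O)cc(-c3ccc(OCOC)cc3OCOC)oc12
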